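**Assumptions (one line each)**
- The target SMILES is (2S)-6,8,3′-triprenylnaringenin, i.e. (2S)-5,7,4′-trihydroxy-6,8,3′-tris(3-methylbut-2-enyl)flavanone. I derived (S) from the `[C@@H]` centre: the CIP order is O > aryl > CH2 > H.
- 4-Hydroxy-3-prenylbenzaldehyde is treated as a purchasable building block.
- Which cinchona pseudo-enantiomer gives (S) must be confirmed against an authentic (S)-flavanone by HPLC and optical rotation.

## Retrosynthesis
1. The flavanone C-ring (C2–O1 bond) is formed last, by an enantioselective intramolecular oxa-Michael addition of the 2′-OH onto a 2′-hydroxychalcone. This sets C2.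
2. The chalcone comes from a Claisen–Schmidt condensation of 3′,5′-diprenyl-phloroacetophenone with 4-hydroxy-3-prenylbenzaldehyde.
3. The symmetric phloroacetophenone C-prenylates at its two equivalent free positions (C3 and C5), so only one regioisomer of the diprenyl compound can form.
4. No protecting groups are used, so no acid-mediated deprotection is needed that could cyclise the prenyl groups onto neighbouring phenols.

## Route

**Step 1**
Reactants: 1 (2′,4′,6′-trihydroxyacetophenone) and 2 (prenyl bromide)
Product: 3 (1-(2,4,6-trihydroxy-3,5-bis(3-methylbut-2-enyl)phenyl)ethan-1-one)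
Conditions: 2 (2.2 equiv), KOH (aq., ~4 equiv), H2O/MeOH, 0 °C → rt, then acidify to pH ~4 with dilute HCl
Reagents that add atoms: prenyl bromide, CC(C)=CCBr (two prenyl groups are incorporated)
Why: Phenoxide C-alkylation (SN2) in aqueous base favours C- over O-alkylation. The two free ring carbons of 1 are equivalent, so dialkylation gives a single regioisomer. The mono-prenyl and over-prenylated (dearomatised) by-products are removed by chromatography. No stereocentre is formed.

**Step 2**
Reactants: 3 and 4 (4-hydroxy-3-(3-methylbut-2-enyl)benzaldehyde)
Product: 5 ((E)-2′,4′,6′,4-tetrahydroxy-3′,5′,3-triprenylchalcone)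
Conditions: KOH (aq., ~50%), EtOH, rt to 50 °C, 2–4 d, then quench at 0 °C with AcOH/H2O to pH ~5
Reagents that add atoms: none (4 is a reactant; loss of H2O)
Why: Claisen–Schmidt (base-mediated aldol condensation) through the poly-phenoxide gives the thermodynamic (E)-enone. A cold, weakly acidic quench and chromatography remove any racemic flavanone formed prematurely. Prenyl alkenes are inert to base. No stereocentre is formed.

**Step 3**
Reactants: 5
Product: 6 ((2S)-6,8,3′-triprenylnaringenin, the target)
Conditions: quinidine- or quinine-derived bifunctional amine–thiourea (20 mol%, the pseudo-enantiomer that leads to the 2S flavanone), toluene (~0.02 M), rt, 3–5 d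
Reagents that add atoms: none (the catalyst is not incorporated; the step is an isomerisation)
Why: Asymmetric intramolecular oxa-Michael (6-endo-trig) cyclisation. The thiourea binds and activates the enone carbonyl, and the tertiary amine delivers the 2′-phenoxide to one face of the β-carbon, setting C2 as (S). The conditions are mild and non-acidic, so the prenyl groups survive. C2 is not touched afterwards, and the 5-OH···O=C chelate slows retro-Michael racemisation.

## Compound list
1 | 2′,4′,6′-trihydroxyacetophenone | CC(=O)c1c(O)cc(O)cc1O | starting material
2 | prenyl bromide (1-bromo-3-methylbut-2-ene) | CC(C)=CCBr | starting material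
3 | 3′,5′-diprenyl-2′,4′,6′-trihydroxyacetophenone | CC(=O)c1c(O)c(CC=C(C)C)c(O)c(CC=C(C)C)c1O | intermediate
4 | 4-hydroxy-3-prenylbenzaldehyde | O=Cc1ccc(O)c(CC=C(C)C)c1 | starting material
5 | (E)-2′,4′,6′,4-tetrahydroxy-3′,5′,3-triprenylchalcone | CC(C)=CCc1cc(/C=C/C(=O)c2c(O)c(CC=C(C)C)c(O)c(CC=C(C)C)c2O)ccc1O | intermediate
6 | (2S)-6,8,3′-triprenylnaringenin | CC(C)=CCc1cc([C@@H]2CC(=O)c3c(O)c(CC=C(C)C)c(O)c(CC=C(C)C)c3O2)ccc1O | target

**Total steps:** 3. **Longest linear sequence:** 3, from compound 1, with 4 bought.

## Three steps most likely to fail
1. **Step 3 (ee and conversion).** The 6′-OH chelate deactivates the enone, and background racemic cyclisation competes.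
   Fallback: cyclise 5 to the racemic flavanone (pyrrolidine or NaOAc, EtOH, reflux), then isolate (S)-6 by preparative chiral-phase HPLC or SFC. Alternatively, use a chalcone isomerase biocatalytic cyclisation.
2. **Step 1 (diprenylation yield).** Mono-prenyl and dearomatised tri-prenyl by-products lower the yield.
   Fallback: change the bond-forming logic. Diiodinate 1 with NIS, then cross-couple with a prenyl-boron or prenyl-zinc reagent under Pd catalysis, with transient phenol protection.
3. **Step 2 (unprotected Claisen–Schmidt).** Yields can be poor, and racemic flavanone can form prematurely.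
   Fallback: protect the phenols of 3 and 4 as MOM ethers, run a standard aldol, then remove the MOM groups under very mild, non-Brønsted-acidic conditions (for example MgBr2·Me2S) before the Step 3 cyclisation. If 4 is not purchasable, make it by ortho-C-prenylation of 4-hydroxybenzaldehyde with prenyl bromide in aqueous NaOH.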